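Readings and results come from a simulation with made-up constants; scatter was added.

**The question.** What share of 26.0 mM of starting material has become target after 40 min in the south run? The east run holds 300 mM of coupling partner against 120 mM of starting material, and the south run has the same excess or more. Starting material is the smaller charge in the east run, and we keep the books in fractions of its charge.

| flask | starting material | coupling partner | time |
|---|---|---|---|
| east | 120 mM | 300 mM |  |
| west | 120 mM | 450 mM |  |
| north-west | 60.0 mM | 300 mM |  |
| south | 26.0 mM | 300 mM | 40 min |

| east run: time / min | east run: [target] / mM | west run: time / min | west run: [target] / mM | north-west run: time / min | north-west run: [target] / mM |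
|---|---|---|---|---|---|
| 3.0 | 1.2 | 3.0 | 4.2 | 3.0 | 1.5 |
| 9.2 | 14.9 | 9.2 | 15.3 | 9.2 | 12.4 |
| 18 | 28.5 | 18 | 31.7 | 18 | 20.4 |
| 28 | 40.9 | 28 | 44.5 | 28 | 25.1 |
| 40 | 50.9 | 40 | 54.8 | 40 | 35.8 |

(readings scatter by 1 mM)

* the exponent of [coupling partner] in the starting rate at the charge of the east run (at the point where two percent of the starting material have become target)
* the exponent of [starting material] in the starting rate at the charge of the east run (at the point where two percent of the starting material have become target) (one fixed amount of target, the same in the runs compared)
* target in the south run at 40 min, as a share of the starting material charged

- Overall: starting material + coupling partner -> target.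
- Constant volume, constant temperature.
- What is held in complexes is read along with the free species.
- An order is taken over about fifteen percent of the charge, up and down.

**The ledger.** Each mole charged stands in one of two entries: target, or still open, whatever form it takes. After 40 min, the east run books 42.4% to target and leaves 57.6% open. The north-west run, with half that charge, books 59.7% and leaves 40.3% open, a larger share turned than in the east run.

**The zero.** A flask first order in starting material has one clock for any charge, so the time to a given share does not depend on the charge. We pool the last 3 readings of a run: the sum of the logarithms of charge over open, divided by the sum of those times, is a first-order clock. It reads 0.0144 min⁻¹ in the east run and 0.0217 min⁻¹ in the north-west run, faster at the smaller charge. The logarithm of that clock ratio over the logarithm of the charge ratio reads 0.589, and we call it the charge exponent. It is zero for first order and one for a rate indifferent to the charge.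

**Our reckoning.** Carrying the north-west clock down to the south charge with the charge exponent gives 0.0355 min⁻¹. After 40 min our south ledger closes at 75.8% target and 24.2% open.

**The forecast.** It puts the south run at 72%, between 58% and 87%, a little below ours. It gives the exponent of coupling partner as 0.2 (0 to 0.5) and that of starting material as 0.45 (0.2 to 0.75). Of the falling rate it says: “That points to product inhibition or catalyst loss.”

**The result.** The south run gives 74.7%. The exponent of starting material is 0.42, and that of coupling partner is 0.31, above the forecast's 0.2. The flask runs on this scheme:

    starting material ⇌ intermediate + by-product (0.09240 min⁻¹, 2.292 M⁻¹ min⁻¹)
    intermediate + coupling partner → target (1.566 M⁻¹ min⁻¹)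
    2 starting material ⇌ idle substrate dimer, settled at all times (51.20 M⁻¹)
    2 coupling partner → lost reagent (0.1332 M⁻¹ min⁻¹)

The south ledger closes with 25.3% open, which is a first-order clock of 0.0344 min⁻¹. Set against the north-west clock, this gives a charge exponent of 0.550 between those two runs, a little below the 0.589 between east and north-west.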